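## The problem

Target 16 is a 5,7-dihydroxyflavone (ring A, pyranone ring C and the phenyl ring B on C2) whose C8 carries C2′ of an N-methylpiperidine. The two ring systems are joined only by the C8–C2′ bond, and ring C is fused to ring A through C4a–C8a. C2′ (R) is the sole stereocentre, so nothing in the molecule can relay chirality to it; it has to come from a catalyst, an auxiliary or the chiral pool. This centre is benzylic to a phloroglucinol-type ring and sits between O1 and the 7-hydroxyl, which makes the compound a phenolic Mannich base. Heat or strong acid can open the C2′–N1′ bond through an ortho-quinone methide and erase the configuration, and hot acid can also open and reclose ring C to the 6-substituted isomer (Wessely–Moser rearrangement). Harsh ether cleavage, acid-driven flavone closures and prolonged heating of free ortho-hydroxy benzylic amines are therefore excluded. The three oxygens of ring A must be told apart (O1 into ring C, O5 and O7 as hydroxyls), and C8 must be distinguished from C6. The enabling feature is that ring C (O1, C2, C3, C4, C4a, C8a) shares the C4a–C8a bond with ring A and has O1 next to C8. An ortho-iodophenol with iodine on C4a and its only free hydroxyl on C8a can then take up C4 from carbon monoxide and C3–C2 with ring B from phenylacetylene, under mild base that leaves C2′ alone.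

## Retrosynthesis

**Ether cleavage (16 from 15).** The last operation cuts only the two O–CH2Ph bonds on O5 and O7 of 15. Benzyl is preferred to methyl, whose removal needs hot strong acid, and to silyl, which would not survive the organolithium step. Reductive debenzylation is not planned, because the benzylic C2′–N1′ bond and the C2=C3 bond would be exposed to hydrogen on palladium. Compound 15 has no free hydroxyl next to C8 (O1 is in ring C, O7 is benzylated), so it is the configurationally safest place to hold the material. The forward step must cleave two aryl ethers at low temperature with a boron Lewis acid and a cation scavenger, without benzylating C6.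

**Ring C (15 from 10, 11 and 12).** The bonds C4a–C4, C4–C3 and O1–C2 are cut. This removes ring C, returns C4 as carbon monoxide 12 and C2–C3 with ring B as phenylacetylene 11, and leaves ortho-iodophenol 10. The neighbouring cuts go through a 2-hydroxyacetophenone (Baker–Venkataraman transposition, or chalcone formation and oxidation). They would need an acetyl group forced onto C4a of a hindered, amine-bearing ring and would finish under hot acid or a hot oxidant, which the Mannich base does not tolerate. The three-component cut takes away nine carbons and one ring in a single step. The forward reaction must carbonylate faster than it couples directly, and must close the six-membered rather than the five-membered ring.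

**Iodide (10 from 9).** The C4a–I bond is cut, back to phenol 9. Iodine cannot be carried from the start, because it would not survive the alkyllithium and hydrogenation steps. It is therefore introduced by electrophilic substitution once O1 is free. The forward step must iodinate once, at C4a (ortho to the free hydroxyl), and not at C6 between the two benzyloxy groups.

**Liberation of O1 (9 from 8).** The O1–H bond is traced to the methoxymethyl ether 8. Keeping O1 masked up to this point means that hydrogenation and N-methylation run on a substrate without a free phenol. This avoids a chelated hydroxy-imine and any benzoxazine or ring-A Mannich chemistry. The forward step must cleave one acetal, spare two benzyl ethers and leave C2′ untouched.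

**N-Methyl group (8 from 7).** The N1′–CH3 bond is cut, back to secondary amine 7. Methylation after the reduction keeps the asymmetric step on a neutral imine and uses a standard reductive amination.

**Stereocentre (7 from 6).** The C2′–H bond is cut, back to cyclic imine 6, which is achiral. Catalytic asymmetric hydrogenation is chosen over an auxiliary on nitrogen, which would cost extra steps, and over a chiral-pool piperidine, which would have to be attached to a fully substituted arene carbon. The forward step has to distinguish the two faces of a C=N bond carrying a doubly ortho-substituted aryl group, by catalyst control alone.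

**Piperidine carbons (6 from 2 and 3).** The C8–C2′ and N1′–C6′ bonds are cut, giving aryllithium 4 (from 2) and 5-bromopentanenitrile 3, with lithium ketimide 5 between them. An N-acyl lactam as the five-carbon electrophile would need an acid step to unmask the amine, which would also strip the O1 acetal. A Mannich reaction of the free phenol with a cyclic imine would give a racemate. The nitrile route reaches 6 in one flask under basic conditions. The forward step needs lithiation between the acetal and a benzyloxy group, addition to the nitrile faster than proton transfer, and a 6-exo-tet closure.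

**Acetal (2 from 1).** The O1–CH2OCH3 bond is cut, back to commercial 3,5-bis(benzyloxy)phenol 1. In 1 the three ring-A oxygens are already differentiated, two as benzyl ethers and one free.

## Roads not taken

**Alternative 1:** The cut is made inside the piperidine, at C2′–C3′ and N1′–C6′. Grignard reagent A2 adds to the C=N bond of the S-configured sulfinyl aldimine A1. A potassium silylamide then lets the sulfinamide nitrogen displace chloride, giving N-sulfinylpiperidine A3.
- Merits: the stereocentre is set by a stoichiometric auxiliary through a well-understood cyclic transition state. Both antipodes of the auxiliary are cheap, and aldimines tolerate a doubly ortho-substituted aryl group well.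
- Weak points: the ortho acetal and methoxy oxygens of A1 can bind magnesium in competition with the sulfinyl oxygen, so the level and even the sense of induction would need checking. A3 carries methyl ethers on the future O5 and O7, and their cleavage needs the strong acid that the Mannich base does not survive. The sequence makes only the piperidine; formylation, condensation, addition–cyclisation, desulfinylation and N-methylation all precede any work on ring C.
- Comparison: in predictability of the stereocentre this road is better than the catalytic hydrogenation of the hindered imine 6. The chosen plan offers in return catalytic chirality, two steps instead of four from the protected phenol to the piperidine, and benzyl ethers that come off at −78 °C.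

**Alternative 2:** The cut runs through ring A, at C8–C8a, C6–C7 and C4a–C8a. Heating cyclobutenone A6 with siloxyalkyne A5, which is derived from (R)-pipecolic acid A4, opens the four-membered ring to a vinylketene. This adds to the alkyne, opens again and closes by 6π-electrocyclisation to phenol A7.
- Merits: the stereocentre comes from the chiral pool, so no asymmetric step is needed. The substitution pattern of ring A is unambiguous, and A7 already has O1 free with O5 and O7 differently protected.
- Weak points: A4 is the unnatural, costly enantiomer. A5 needs several steps and is sensitive. A hindered α-branched alkyne next to a carbamate is a demanding partner at the required temperature. The ethyl ether on O5 is harder to remove than a benzyl ether. The carbamate must be turned into N-methyl before a flavone carbonyl is present, and ring C still has to be built.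
- Comparison: this road is superior in stereochemical certainty and in the regiochemistry of ring A. The chosen plan is shorter, starts from an inexpensive phloroglucinol ether and ends with a deprotection at −78 °C.

**Alternative 3:** The cut is the N1′–C2′ bond on a preformed flavone. A bulky chiral BINOL-derived phosphoric acid dehydrates the racemic C8 benzylic alcohol A8 to the ortho-quinone methide and steers 6-exo attack of the carbamate nitrogen on C2′, giving A9.
- Merits: it is stereoconvergent from a racemate, late-stage and convergent. It turns the reactivity that threatens the stereocentre into the bond-forming event, and would be the shortest route if selective.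
- Weak points: enantioselective closure of a carbamate onto such a quinone methide to a 2-arylpiperidine has little direct precedent. The free 5- and 7-hydroxyls and the flavone carbonyl compete for the catalyst. The same acid can reopen the product. A8 requires C8-selective acylation of a 5,7-dihydroxyflavone. A9 must then lose its carbamate under acid, with the 7-hydroxyl free, before N-methylation.
- Comparison: this road wins on convergence. The chosen plan sets C2′ by an established reaction class on a fully protected substrate, and closes ring C afterwards under basic conditions that do not ionise the C2′–N1′ bond.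

Key step: step 7

Assumption: the sense of induction of the iridium catalyst on the hindered imine 6 cannot be inferred from unhindered models, so the ligand antipode that gives the R amine is taken to be fixed by a test reduction.

## Route

Step 1
Reactants: 1 3,5-bis(benzyloxy)phenol
Product: 2 1,3-bis(benzyloxy)-5-(methoxymethoxy)benzene
Conditions: NaH, MOMCl, DMF, 0 °C → rt
Reagents that add atoms: chloromethyl methyl ether (MOMCl), COCCl
Why: Williamson-type O-alkylation of the sodium phenoxide with a reactive α-chloro ether; the acetal later directs lithiation and is the one oxygen substituent that mild acid removes while the benzyl ethers stay.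

Step 2
Reactants: 2 1,3-bis(benzyloxy)-5-(methoxymethoxy)benzene; 3 5-bromopentanenitrile
Product: 6 6-[2,4-bis(benzyloxy)-6-(methoxymethoxy)phenyl]-2,3,4,5-tetrahydropyridine, via aryllithium 4 (not isolated), via N-lithio ketimine 5 (not isolated)
Conditions: n-BuLi (1.05 equiv), TMEDA, Et2O, 0 °C; then 3, THF, −78 °C → rt
Reagents that add atoms: none
Why: Directed ortho-metalation: the acetal oxygens hold the base at the C–H flanked by OMOM and OBn (two equivalent sites) to give 4; addition of 4 to the nitrile gives 5, whose nitrogen displaces bromide in a 6-exo-tet alkylation on warming, the known one-flask route from organolithiums and ω-bromonitriles to cyclic imines. No acid is involved, so the acetal on O1 is kept.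

Step 3
Reactants: 6 6-[2,4-bis(benzyloxy)-6-(methoxymethoxy)phenyl]-2,3,4,5-tetrahydropyridine
Product: 7 (2R)-2-[2,4-bis(benzyloxy)-6-(methoxymethoxy)phenyl]piperidine
Conditions: [Ir(cod)Cl]2 (1 mol%), f-Binaphane Fe(C5H4PC22H16)2 (2.2 mol%, antipode giving R), I2 (4 mol%, premixed with the catalyst), H2 (50 bar), toluene, rt
Reagents that add atoms: none
Why: Iridium-catalysed asymmetric hydrogenation of a 2-aryl cyclic imine, an established reaction class; the C2′ stereocentre is set by catalyst control alone, the chiral bisphosphine differentiating the two faces of C2′=N1′, and the benzyl and methoxymethyl ethers are inert to the homogeneous catalyst.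

Step 4
Reactants: 7 (2R)-2-[2,4-bis(benzyloxy)-6-(methoxymethoxy)phenyl]piperidine
Product: 8 (2R)-2-[2,4-bis(benzyloxy)-6-(methoxymethoxy)phenyl]-1-methylpiperidine
Conditions: aq. CH2O, NaBH(OAc)3, ClCH2CH2Cl, rt
Reagents that add atoms: formaldehyde, C=O
Why: Reductive amination through the N-methylene iminium ion; with O1 still masked there is no benzoxazine formation and no Mannich reaction on ring A, and C2′ is not involved.

Step 5
Reactants: 8 (2R)-2-[2,4-bis(benzyloxy)-6-(methoxymethoxy)phenyl]-1-methylpiperidine
Product: 9 3,5-bis(benzyloxy)-2-[(2R)-1-methylpiperidin-2-yl]phenol
Conditions: HCl (3 M in MeOH), 0 °C → rt; then aq. NaHCO3, 0 °C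
Reagents that add atoms: none
Why: Acid-catalysed acetal exchange of the aryl methoxymethyl ether with methanol, to which benzyl ethers are stable; the nitrogen stays protonated, so no phenoxide–ammonium pair can push the C2′–N1′ bond open, and the doubly ortho-substituted benzylic position ionises slowly at room temperature.

Step 6
Reactants: 9 3,5-bis(benzyloxy)-2-[(2R)-1-methylpiperidin-2-yl]phenol
Product: 10 3,5-bis(benzyloxy)-2-iodo-6-[(2R)-1-methylpiperidin-2-yl]phenol
Conditions: NIS (1.0 equiv), CH2Cl2, −40 → 0 °C, dark
Reagents that add atoms: N-iodosuccinimide, O=C1CCC(=O)N1I
Why: Electrophilic aromatic iodination of an electron-rich phenol; the position ortho to the free hydroxyl (C4a, between OH and one OBn) is less hindered than C6 between two benzyloxy groups and is activated by the amine-hydrogen-bonded O1, in line with the ortho-iodination of 3,5-dialkoxyphenols, and one equivalent at low temperature limits di-iodination.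

Step 7
Reactants: 10 3,5-bis(benzyloxy)-2-iodo-6-[(2R)-1-methylpiperidin-2-yl]phenol; 11 phenylacetylene; 12 carbon monoxide
Product: 15 5,7-bis(benzyloxy)-8-[(2R)-1-methylpiperidin-2-yl]-2-phenyl-4H-chromen-4-one, via ynone 13 (not isolated), via aminoenone 14 (not isolated)
Conditions: PdCl2(PPh3)2 (5 mol%), CO (10 bar), Et2NH, 60 °C
Reagents that add atoms: none
Why: PdCl2(PPh3)2 is reduced in the amine to zerovalent palladium, which inserts into the C4a–I bond of 10; CO insertion gives the aroylpalladium iodide, and amine-assisted transfer of the acetylide of 11 with reductive elimination forms C4a–C4 and C4–C3 in ynone 13. Diethylamine then adds to C2 of 13 to give β-aminoenone 14, and the O1 hydroxyl displaces the amine at C2 by addition–elimination, forming O1–C2. The closest known reaction is the palladium-catalysed carbonylative coupling–cyclisation of ortho-iodophenols with terminal alkynes in secondary amines, which gives flavones. Ring C closes in the 6-endo mode (6-endo-dig oxa-Michael addition on 13, or its 6-endo-trig addition–elimination equivalent on 14); 5-exo closure at C3 to an aurone is suppressed because the amine adduct fixes the electrophilic site at C2. No stereocentre is created, and C2′ is a spectator with no base-labile bond. The step needs carbonylation to outrun direct alkynylation, which copper-free conditions and CO pressure secure, and it needs 8- rather than 6-substitution, which the substrate secures because iodine sits on C4a and O1 is the only free hydroxyl. The tertiary amine of 10 cannot be acylated, and 60 °C is kept as the ceiling so that the ortho-hydroxy benzylic amine does not open thermally.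

Step 8
Reactants: 15 5,7-bis(benzyloxy)-8-[(2R)-1-methylpiperidin-2-yl]-2-phenyl-4H-chromen-4-one
Product: 16 5,7-dihydroxy-8-[(2R)-1-methylpiperidin-2-yl]-2-phenyl-4H-chromen-4-one
Conditions: BCl3 (6 equiv), C6HMe5 (6 equiv), CH2Cl2, −78 °C; then MeOH, −78 → 0 °C
Reagents that add atoms: none
Why: Lewis-acid debenzylation of aryl benzyl ethers: BCl3 binds the ether oxygens (O5 assisted by chelation to the C4 carbonyl) and the benzyl cation is trapped by pentamethylbenzene in a Friedel–Crafts reaction before it can alkylate C6; at −78 °C the pyranone and the C2′–N1′ bond should stay intact.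

## Compound list

1 | 3,5-bis(benzyloxy)phenol | Oc1cc(OCc2ccccc2)cc(OCc2ccccc2)c1 | starting material
2 | 1,3-bis(benzyloxy)-5-(methoxymethoxy)benzene | COCOc1cc(OCc2ccccc2)cc(OCc2ccccc2)c1 | intermediate
3 | 5-bromopentanenitrile | N#CCCCCBr | starting material
4 | [2,4-bis(benzyloxy)-6-(methoxymethoxy)phenyl]lithium | [Li]c1c(OCOC)cc(OCc2ccccc2)cc1OCc1ccccc1 | intermediate
5 | lithium 1-[2,4-bis(benzyloxy)-6-(methoxymethoxy)phenyl]-5-bromopentan-1-iminide | [Li]N=C(CCCCBr)c1c(OCOC)cc(OCc2ccccc2)cc1OCc1ccccc1 | intermediate
6 | 6-[2,4-bis(benzyloxy)-6-(methoxymethoxy)phenyl]-2,3,4,5-tetrahydropyridine | COCOc1cc(OCc2ccccc2)cc(OCc2ccccc2)c1C1=NCCCC1 | intermediate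
7 | (2R)-2-[2,4-bis(benzyloxy)-6-(methoxymethoxy)phenyl]piperidine | N1CCCC[C@@H]1c1c(OCOC)cc(OCc2ccccc2)cc1OCc1ccccc1 | intermediate
8 | (2R)-2-[2,4-bis(benzyloxy)-6-(methoxymethoxy)phenyl]-1-methylpiperidine | CN1CCCC[C@@H]1c1c(OCOC)cc(OCc2ccccc2)cc1OCc1ccccc1 | intermediate
9 | 3,5-bis(benzyloxy)-2-[(2R)-1-methylpiperidin-2-yl]phenol | CN1CCCC[C@@H]1c1c(O)cc(OCc2ccccc2)cc1OCc1ccccc1 | intermediate
10 | 3,5-bis(benzyloxy)-2-iodo-6-[(2R)-1-methylpiperidin-2-yl]phenol | CN1CCCC[C@@H]1c1c(O)c(I)c(OCc2ccccc2)cc1OCc1ccccc1 | intermediate
11 | phenylacetylene (ethynylbenzene) | C#Cc1ccccc1 | starting material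
12 | carbon monoxide | [C-]#[O+] | starting material
13 | 1-{4,6-bis(benzyloxy)-2-hydroxy-3-[(2R)-1-methylpiperidin-2-yl]phenyl}-3-phenylprop-2-yn-1-one | CN1CCCC[C@@H]1c1c(O)c(C(=O)C#Cc2ccccc2)c(OCc2ccccc2)cc1OCc1ccccc1 | intermediate
14 | 1-{4,6-bis(benzyloxy)-2-hydroxy-3-[(2R)-1-methylpiperidin-2-yl]phenyl}-3-(diethylamino)-3-phenylprop-2-en-1-one | CN1CCCC[C@@H]1c1c(O)c(C(=O)C=C(N(CC)CC)c2ccccc2)c(OCc2ccccc2)cc1OCc1ccccc1 | intermediate
15 | 5,7-bis(benzyloxy)-8-[(2R)-1-methylpiperidin-2-yl]-2-phenyl-4H-chromen-4-one | CN1CCCC[C@@H]1c1c(OCc2ccccc2)cc(OCc2ccccc2)c2c(=O)cc(-c3ccccc3)oc12 | intermediate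
16 | 5,7-dihydroxy-8-[(2R)-1-methylpiperidin-2-yl]-2-phenyl-4H-chromen-4-one | CN1CCCC[C@@H]1c1c(O)cc(O)c2c(=O)cc(-c3ccccc3)oc12 | target

## Step count and least certain steps

Total steps: 8. Longest linear sequence: 8 steps (1 to 16); 3, 11 and 12 enter as commercial components in single steps.

**Step 7 (key step).** Oxidative addition into an electron-rich, doubly ortho-substituted aryl iodide that is partly present as its phenoxide may be slow. Capture of the aroylpalladium species by diethylamine (amide formation) or direct alkynylation without CO could then take over. Raising the temperature to compensate would invite thermal opening of the ortho-hydroxy benzylic amine and loss of configuration. The fallback avoids palladium and carbon monoxide but forms the same bonds. It sets out from 10: two equivalents of n-BuLi in THF at −78 °C deprotonate O1 and exchange iodine for lithium, giving lithium 3,5-bis(benzyloxy)-2-lithio-6-[(2R)-1-methylpiperidin-2-yl]phenolate F1. F1 is acylated with N-methoxy-N-methyl-3-phenylprop-2-ynamide F2, prepared beforehand from phenylpropiolic acid. This returns to the route at ynone 13, which is now isolated and closed with diethylamine at room temperature to 15.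

**Step 3.** The two ortho oxygen substituents twist the aryl ring out of the C=N plane and crowd the imine carbon, so slow turnover and poor facial discrimination by the catalyst are the likely failures. The fallback replaces asymmetric catalysis by resolution. From 6, reduction with NaBH4 in methanol gives racemic 2-[2,4-bis(benzyloxy)-6-(methoxymethoxy)phenyl]piperidine F3. Fractional crystallisation with di-O-p-toluoyltartaric acid is meant to deposit the (2R)-piperidinium hydrogen di-O-p-toluoyltartrate F4; the acid is used as whichever enantiomer makes this the less soluble salt. Basification with aqueous NaOH returns 7.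

**Step 2.** Proton transfer from the α-methylene of the nitrile to the hindered aryllithium may compete with addition, and the ketimide may close slowly onto the bromide. Lithiation between the two benzyloxy groups or at a benzylic methylene is a second source of loss. The fallback separates acylation from nitrogen introduction. From 2, aryllithium 4 is generated as before and acylated with 5-chloro-N-methoxy-N-methylpentanamide F5, made in one step from 5-chloropentanoyl chloride. This gives 1-[2,4-bis(benzyloxy)-6-(methoxymethoxy)phenyl]-5-chloropentan-1-one F6. Displacement with NaN3 in DMF gives 5-azido-1-[2,4-bis(benzyloxy)-6-(methoxymethoxy)phenyl]pentan-1-one F7. PPh3 in THF then effects a Staudinger reduction and intramolecular aza-Wittig closure, returning to 6.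

**Step 6.** Iodination may go to C6 (para to the hydroxyl), go twice, or be accompanied by oxidation of the tertiary amine by the iodinating agent. The fallback replaces electrophilic substitution by directed metalation. From 8, n-BuLi/TMEDA in Et2O at 0 °C lithiates next to the acetal, and quenching with I2 at −78 °C gives (2R)-2-[4,6-bis(benzyloxy)-3-iodo-2-(methoxymethoxy)phenyl]-1-methylpiperidine F8. Methanolic HCl then removes the acetal and returns to 10.

**Step 5.** Heterolysis of the benzylic C2′–N1′ bond of the ammonium salt, assisted by the three ring oxygens, would lead to reclosure with loss of configuration or to capture by methanol. The fallback moves the acid step ahead of the stereocentre. From 6, methanolic HCl gives 3,5-bis(benzyloxy)-2-(3,4,5,6-tetrahydropyridin-2-yl)phenol F9. The same iridium-catalysed hydrogenation gives 3,5-bis(benzyloxy)-2-[(2R)-piperidin-2-yl]phenol F10, and reductive methylation with formaldehyde and NaBH(OAc)3 returns to 9.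

## Further compounds

F1 | step 7 | lithium 3,5-bis(benzyloxy)-2-lithio-6-[(2R)-1-methylpiperidin-2-yl]phenolate | CN1CCCC[C@@H]1c1c(O[Li])c([Li])c(OCc2ccccc2)cc1OCc1ccccc1
F2 | step 7 | N-methoxy-N-methyl-3-phenylprop-2-ynamide | CON(C)C(=O)C#Cc1ccccc1
F3 | step 3 | racemic 2-[2,4-bis(benzyloxy)-6-(methoxymethoxy)phenyl]piperidine | N1CCCCC1c1c(OCOC)cc(OCc2ccccc2)cc1OCc1ccccc1
F4 | step 3 | (2R)-2-[2,4-bis(benzyloxy)-6-(methoxymethoxy)phenyl]piperidinium hydrogen 2,3-bis[(4-methylbenzoyl)oxy]butanedioate (the acid, a single enantiomer, is drawn without stereodescriptors) | N1CCCC[C@@H]1c1c(OCOC)cc(OCc2ccccc2)cc1OCc1ccccc1.OC(=O)C(OC(=O)c1ccc(C)cc1)C(OC(=O)c1ccc(C)cc1)C(O)=O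
F5 | step 2 | 5-chloro-N-methoxy-N-methylpentanamide | CON(C)C(=O)CCCCCl
F6 | step 2 | 1-[2,4-bis(benzyloxy)-6-(methoxymethoxy)phenyl]-5-chloropentan-1-one | ClCCCCC(=O)c1c(OCOC)cc(OCc2ccccc2)cc1OCc1ccccc1
F7 | step 2 | 5-azido-1-[2,4-bis(benzyloxy)-6-(methoxymethoxy)phenyl]pentan-1-one | [N-]=[N+]=NCCCCC(=O)c1c(OCOC)cc(OCc2ccccc2)cc1OCc1ccccc1
F8 | step 6 | (2R)-2-[4,6-bis(benzyloxy)-3-iodo-2-(methoxymethoxy)phenyl]-1-methylpiperidine | CN1CCCC[C@@H]1c1c(OCOC)c(I)c(OCc2ccccc2)cc1OCc1ccccc1
F9 | step 5 | 3,5-bis(benzyloxy)-2-(3,4,5,6-tetrahydropyridin-2-yl)phenol | Oc1cc(OCc2ccccc2)cc(OCc2ccccc2)c1C1=NCCCC1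
F10 | step 5 | 3,5-bis(benzyloxy)-2-[(2R)-piperidin-2-yl]phenol | N1CCCC[C@@H]1c1c(O)cc(OCc2ccccc2)cc1OCc1ccccc1
A1 | alternative 1 | (S)-N-{(E)-[2,4-dimethoxy-6-(methoxymethoxy)phenyl]methylidene}-2-methylpropane-2-sulfinamide | CC(C)(C)[S@](=O)/N=C/c1c(OCOC)cc(OC)cc1OC
A2 | alternative 1 | 4-chlorobutylmagnesium bromide | ClCCCC[Mg]Br
A3 | alternative 1 | (2R)-1-[(S)-tert-butylsulfinyl]-2-[2,4-dimethoxy-6-(methoxymethoxy)phenyl]piperidine | CC(C)(C)[S@](=O)N1CCCC[C@@H]1c1c(OCOC)cc(OC)cc1OC
A4 | alternative 2 | (2R)-piperidine-2-carboxylic acid | N1CCCC[C@@H]1C(O)=O
A5 | alternative 2 | tert-butyl (2R)-2-{[tri(propan-2-yl)silyl]oxyethynyl}piperidine-1-carboxylate | CC(C)(C)OC(=O)N1CCCC[C@@H]1C#CO[Si](C(C)C)(C(C)C)C(C)C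
A6 | alternative 2 | 3-ethoxycyclobut-2-en-1-one | CCOC1=CC(=O)C1
A7 | alternative 2 | tert-butyl (2R)-2-[4-ethoxy-2-hydroxy-6-(triisopropylsilyloxy)phenyl]piperidine-1-carboxylate | CC(C)(C)OC(=O)N1CCCC[C@@H]1c1c(O)cc(OCC)cc1O[Si](C(C)C)(C(C)C)C(C)C
A8 | alternative 3 | racemic tert-butyl N-[5-(5,7-dihydroxy-4-oxo-2-phenyl-4H-chromen-8-yl)-5-hydroxypentyl]carbamate | CC(C)(C)OC(=O)NCCCCC(O)c1c(O)cc(O)c2c(=O)cc(-c3ccccc3)oc12
A9 | alternative 3 | tert-butyl (2R)-2-(5,7-dihydroxy-4-oxo-2-phenyl-4H-chromen-8-yl)piperidine-1-carboxylate | CC(C)(C)OC(=O)N1CCCC[C@@H]1c1c(O)cc(O)c2c(=O)cc(-c3ccccc3)oc12
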